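Blue holds 31 mM of starting material against 34.1 mM of partner, with 0.31 mM of free catalyst and 46.0 mM of scavenger; green holds twice that scavenger.

- blue: starting material 31 mM; partner 34.1 mM; scavenger 46.0 mM; free catalyst 0.31 mM; time 10 min
- green: starting material 31 mM; partner 34.1 mM; scavenger 93.0 mM; free catalyst 0.31 mM; time 10 min

    partner + free catalyst → catalyst intermediate A (k1 = 380 M⁻¹ s⁻¹)
    starting material + catalyst intermediate A → catalyst intermediate B (k2 = 1900 M⁻¹ s⁻¹)
    catalyst intermediate B ⇌ catalyst intermediate C (K3 = 0.95, k3 = 490 s⁻¹)
    catalyst intermediate C → released group + catalyst intermediate D (k4 = 14 s⁻¹)
    catalyst intermediate D → free catalyst + target (k5 = 52 s⁻¹)
    partner + released group ⇌ idle adduct, settled at all times (K6 = 410 M⁻¹)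
    scavenger + released group → scavenged by-product (k7 = 2.3 M⁻¹ s⁻¹)
    partner → decomposed reagent (k8 = 0.013 s⁻¹)

- released group is meant together with its idle adduct
- run time (blue): 10 min

- part of the starting material that has reacted at the end, blue
- part of the starting material that has reacted at the end, green
- what raising the concentration of scavenger from its lowest to its highest value here does to the part of the starting material that has reacted (changes below 5 percentage points count as none) (it falls / no change / it rises)

A molecule of free partner stands at a fork: it meets free catalyst in step 1, or it decomposes in step 8. Its chance of entering the cycle is k1·c(free catalyst) divided by that same term plus k8, so the fork depends on how much catalyst is free at that moment. c(scavenger) does not appear in it.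

In the first instants of either flask the catalyst is all free, and this reckoning puts the fork at 0.901. Free catalyst then picks up partner at 13.0 s⁻¹. One passage through the other forms takes 0.183 s, and at the charged amounts the longest stay is in catalyst intermediates B and C, the resting state of that moment. At the charged c(partner) the free share of the catalyst is therefore 0.297, and the fork drops to 0.729.

In the middle, each turn gives one released group. While c(partner) stands near its charge, that group lies mostly in the idle adduct, which holds partner away from both paths. At its charged amount in blue, the scavenger removes free released group with a half-life of 0.11 min.

Towards the end, as c(partner) falls, this reckoning expects the catalyst free again and the fork back at its first value. The mean of the two ends, taken as the partner's fork share φ = 0.815, puts 27.8 mM of partner through the cycle. That is less than the charged starting material, so partner is the limiting reagent, and this reckoning gives 89.6% for both flasks. Decomposition alone has a half-life of 0.889 min, shorter than the run, so conversion should stop well inside the run.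

The forecast gives 91% for blue, 90% for green and no change, on the ground that “the partner runs out first and the conversion is set by the few mM of it lost to decomposition early on”. Its blue figure stands 1.4 percentage points above this reckoning, and its green figure 0.40 points above.

The simulation gives 91.7% in blue and 91.3% in green, a difference of −0.39 points that counts as no change. In blue at 0.758 min, partner has a half-life of 0.11 min by step 1 against 0.89 min by decomposition, a fork of 0.890. Blue ends with 5.66 mM of decomposed reagent, so 0.834 of its partner took the cycle, against φ of 0.815. A neighbour of blue charged with 14 mM of partner has a reckoned free share of 0.507 at its start, which gives φ = 0.861 and a reckoned 38.9% of its starting material reacted. That neighbour ends at 39.3%.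

The numbers of this flask were drawn at random within sensible limits; the rest is arithmetic.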